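With time, the ash run loses starting material on a nearly first-order curve, and a flask with a different charge of capture agent can be built on that curve one process at a time.

- ash: starting material 3 M; capture agent 1.3 M; free catalyst 10 mol%; run made earlier
- flask: starting material 3.0 M; capture agent 0.900 M; free catalyst 10 mol%; time 6.0 min

ash run (percent of the starting material charged)

| time / min | target / % | trapped intermediate / % |
|---|---|---|
| 0.667 | 6.4 | 0.4 |
| 2.00 | 22.4 | 1.0 |
| 3.00 | 31.7 | 2.4 |
| 5.00 | 45.7 | 2.6 |
| 8.00 | 60.3 | 4.3 |

(readings scatter by 0.5 percentage points)

- a reading or a percentage of target counts all its forms, free or not
- the concentration of target that is asked is that of its free form alone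
- no earlier run changes the charge of capture agent; that part of a forecast is a guess

- concentration of target (only what is free in solution) at 6.0 min, in M
- concentration of trapped intermediate at 6.0 min, in M

First the main step. At 8.00 min the ash run reads 60.3% target and 4.3% trapped intermediate, so 35.4% of the starting material counts as unreacted, which gives a first-order constant of 0.130 min⁻¹. Taking this constant as independent of capture agent, which is a guess, the flask converts 54.1% by 6.0 min.

Next the capture. In the ash run, trapped intermediate over target reads 0.0757, 0.0569 and 0.0713 at the last three times, level within the scatter, so this branch can be reckoned as a correction to the main step. The capture ratio s, a selectivity factor, is trapped intermediate per target, divided by the charged c(capture agent); the last reading of the ash run gives 0.0549 L mol⁻¹. Assuming first order in capture agent, another guess, the flask's 0.900 M gives a ratio of 0.0494, which splits the conversion into 1.55 M target and 0.0764 M trapped intermediate.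

Last, bound target. The readings count it together with the free form and give it no size, so this reckoning subtracts nothing.

The forecast, which says “I subtract about 0.1 M”, stands lower on free target than this reckoning, at 1.45 M, with 0.07 M trapped intermediate.

The flask gives 1.61 M free target and 0.0755 M trapped intermediate.

    starting material + free catalyst → catalyst intermediate A (k = 0.0175 L mol⁻¹ s⁻¹)
    catalyst intermediate A → catalyst intermediate B (k = 0.206 s⁻¹)
    catalyst intermediate B ⇌ free catalyst + target (K = 9.50 M, k = 0.0636 s⁻¹)
    capture agent + catalyst intermediate B → trapped intermediate (k = 0.00290 L mol⁻¹ s⁻¹)
    free catalyst + target ⇌ idle complex (K = 0.0760 L mol⁻¹, k = 0.0391 L mol⁻¹ s⁻¹)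

Applied to the flask's simulated target of 54.1%, all forms counted, the product of s, c(capture agent) and c(target) gives 0.0801 M trapped intermediate, against the 0.0755 M found. The neighbouring flask has the same charges and is read at 10 min, where it holds 70.3% target, all forms counted. The same product gives 0.104 M, and the neighbouring flask holds 0.107 M trapped intermediate.

All runs were computed on assumed constants; scatter was added.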